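The route rests on cutting the A ring out of the flavanonol at C4a–C5 and C8–C8a. Ring A (C4a, C5, C6, C7, C8, C8a) is a 5-hydroxy-7-methoxy-8-prenyl benzene fused to ring C along C4a–C8a. That bond is the enone C=C of a 2,3-dihydropyran-4-one that already holds the C2 aryl and C3 oxygen stereocentres. In one operation, cycloaddition of a prenylated 1,3-dioxygenated silyl ketene acetal diene to this bond, then loss of sulfenic acid and methanol, should build the complete, regiodefined A ring while C2 and C3 stay untouched. The dienophile is (2R,3R)-3-TBSO-2-(4-TBSO-3-methoxyphenyl)-5-(p-tolylsulfinyl)-2,3-dihydropyran-4-one.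

Key step: step 10

Remarks on the chemistry
- Ar = 4-(tert-butyldimethylsilyloxy)-3-methoxyphenyl. Pyranone C5 and C6 become chromanone C4a and C8a.
- Assumption: (S)-BINOL is taken as the ligand antipode that directs Si-face attack in step 2, by analogy with BINOL–titanium additions to aryl aldehydes; if the sense is opposite for this aldehyde, (R)-BINOL is used.
- C2 keeps its spatial arrangement from 5 to 8; its descriptor changes from S to R only because C3 gains priority once it carries oxygen.
- Sulfoxide 12 is carried as a mixture of sulfur epimers and diene 17 as its geometric mixture; sulfur and the diene geometry are both erased in step 10.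

Step 1
Reactants: 1 vanillin
Product: 2 4-(tert-butyldimethylsilyloxy)-3-methoxybenzaldehyde
Conditions: TBSCl, imidazole, DMF, rt
Reagents that add atoms: tert-butyldimethylsilyl chloride, CC(C)(C)[Si](C)(C)Cl
Why: Silyl ether formation masks the acidic phenol, which would otherwise quench the Lewis acid of step 2 and the bases used later.

Step 2
Reactants: 2 4-(tert-butyldimethylsilyloxy)-3-methoxybenzaldehyde; 3 Danishefsky's diene
Product: 5 (S)-2-Ar-2,3-dihydro-4H-pyran-4-one, via aldol adduct 4 (not isolated)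
Conditions: (S)-BINOL (20 mol%), Ti(OiPr)4 (10 mol%), 4 Å MS, Et2O, −20 °C→rt; then TFA, CH2Cl2, 0 °C
Reagents that add atoms: none
Why: Catalytic asymmetric hetero-Diels–Alder reaction in its Mukaiyama aldol–cyclisation form, in which the BINOL–titanium Lewis acid should expose the Si face of the aldehyde to the diene terminus and so set C2, after which TFA closes the ring with loss of methanol and the silyl group.

Step 3
Reactants: 5 (S)-2-Ar-2,3-dihydro-4H-pyran-4-one
Product: 8 (2R,3R)-2-Ar-3-hydroxy-2,3-dihydro-4H-pyran-4-one, via silyl dienol ether 6 (not isolated), via 3-O-TMS ketone 7 (not isolated)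
Conditions: LDA, TMSCl (in situ), THF, −78 °C; then DMDO, acetone/CH2Cl2, −78 °C; then citric acid, MeOH, 0 °C
Reagents that add atoms: dimethyldioxirane, CC1(C)OO1
Why: Rubottom oxidation, in which kinetic α′-deprotonation of the vinylogous ester with immediate silylation gives the 4-silyloxy-2H-pyran and its C3=C4 bond should take oxygen from DMDO on the face opposite the C2 aryl group, so that the new C3–O bond is trans to the aryl (3R).

Step 4
Reactants: 8 (2R,3R)-2-Ar-3-hydroxy-2,3-dihydro-4H-pyran-4-one
Product: 9 (2R,3R)-2-Ar-3-(tert-butyldimethylsilyloxy)-2,3-dihydro-4H-pyran-4-one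
Conditions: TBSOTf, 2,6-lutidine, CH2Cl2, −78 °C
Reagents that add atoms: tert-butyldimethylsilyl triflate, CC(C)(C)[Si](C)(C)OS(=O)(=O)C(F)(F)F
Why: Silyl ether formation on the secondary alcohol with a silyl triflate and a hindered base, at a temperature where the C3 centre next to the ketone should not enolise.

Step 5
Reactants: 9 (2R,3R)-2-Ar-3-(tert-butyldimethylsilyloxy)-2,3-dihydro-4H-pyran-4-one
Product: 11 (2R,3R)-2-Ar-3-(tert-butyldimethylsilyloxy)-5-(p-tolylthio)-2,3-dihydro-4H-pyran-4-one, via chloro sulfide adduct 10 (not isolated)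
Conditions: p-TolSCl (from (p-TolS)2 and SO2Cl2, CH2Cl2, 0 °C), CH2Cl2, −78 °C; then Et3N, −78→0 °C
Reagents that add atoms: p-toluenesulfenyl chloride, Cc1ccc(SCl)cc1 (generated from di-p-tolyl disulfide, Cc1ccc(SSc2ccc(C)cc2)cc1)
Why: Electrophilic α-sulfenylation of the enone by addition–elimination, in which the sulfenyl chloride should add across the enol ether bond with sulfur at the nucleophilic C5 and chloride at the oxocarbenium carbon C6, and triethylamine then removes the acidic C5–H to expel chloride and restore the enone.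

Step 6
Reactants: 11 (2R,3R)-2-Ar-3-(tert-butyldimethylsilyloxy)-5-(p-tolylthio)-2,3-dihydro-4H-pyran-4-one
Product: 12 (2R,3R)-2-Ar-3-(tert-butyldimethylsilyloxy)-5-(p-tolylsulfinyl)-2,3-dihydro-4H-pyran-4-one (both sulfur epimers)
Conditions: mCPBA (1.0 equiv), CH2Cl2, −78 °C
Reagents that add atoms: m-chloroperbenzoic acid, OOC(=O)c1cccc(Cl)c1
Why: Sulfide-to-sulfoxide oxidation with one equivalent of peracid at low temperature, where sulfur is far more nucleophilic than the push–pull C=C bond, the arene or the silyl ethers; the new sulfur centre is left uncontrolled because it is lost in step 10.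

Step 7
Reactants: 13 methyl acetoacetate; 14 prenyl bromide
Product: 15 methyl 7-methyl-3-oxooct-6-enoate
Conditions: NaH, THF, 0 °C; n-BuLi, 0 °C; then 14, 0 °C→rt; 1 M HCl
Reagents that add atoms: none
Why: Weiler dianion alkylation, in which the γ-carbanion of the acetoacetate dianion is the more reactive site and should displace the allylic bromide by SN2 substitution without touching C2.

Step 8
Reactants: 15 methyl 7-methyl-3-oxooct-6-enoate
Product: 16 methyl (E)-3-methoxy-7-methylocta-2,6-dienoate
Conditions: HC(OMe)3, H2SO4 (cat.), MeOH, rt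
Reagents that add atoms: trimethyl orthoformate, COC(OC)OC
Why: Acid-catalysed enol ether formation (ketalisation, then loss of methanol) should give the conjugated E β-methoxy enoate, the geometry that places the C4 methylene syn to the ester for the next deprotonation.

Step 9
Reactants: 16 methyl (E)-3-methoxy-7-methylocta-2,6-dienoate
Product: 17 1,3-dimethoxy-7-methyl-1-(trimethylsilyloxy)octa-1,3,6-triene
Conditions: LDA, THF, −78 °C; TMSCl, −78 °C→rt; pentane, filtration (non-aqueous)
Reagents that add atoms: trimethylsilyl chloride, C[Si](C)(C)Cl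
Why: Silyl ketene acetal formation, in which LDA removes a γ-proton (C4) of the β-methoxy enoate and O-silylation of the extended enolate gives a Brassard-type diene carrying the prenyl group on its nucleophilic terminus.

Step 10
Reactants: 12 (2R,3R)-2-Ar-3-(tert-butyldimethylsilyloxy)-5-(p-tolylsulfinyl)-2,3-dihydro-4H-pyran-4-one; 17 1,3-dimethoxy-7-methyl-1-(trimethylsilyloxy)octa-1,3,6-triene
Product: 20 (2R,3R)-2-Ar-3-(tert-butyldimethylsilyloxy)-5-hydroxy-7-methoxy-8-(3-methylbut-2-enyl)chroman-4-one, via cycloadduct 18 (not isolated), via 5-O-TMS ether 19 (not isolated)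
Conditions: 17 (3 equiv), toluene, rt→60 °C; then SiO2, wet CH2Cl2, rt
Reagents that add atoms: none
Why: Proposed new method: the electron-rich diene 17 should add across the C5=C6 bond of 12, made electron-poor by the ketone and the sulfinyl group, with the prenyl-bearing nucleophilic terminus C4 of the diene bonding to C6 (β to the ketone, the future C8a) and the ketene acetal carbon C1 bonding to C5 (the future C4a); syn-elimination of p-toluenesulfenic acid from adduct 18 then restores C4a=C8a, 1,4-loss of methanol aromatises the ring to the 5-O-TMS ether 19, and work-up frees the hydrogen-bonded 5-OH. The closest known reactions are cycloaddition–aromatisation sequences of Brassard- and Danishefsky-type dienes with sulfinyl- or halo-substituted quinones and enones and with 3-activated chromones; a β-oxygenated sulfinyl dihydropyranone that is not benzo-fused has not served as the 2π partner. Ring A is closed by an intermolecular [4+2] cycloaddition that forms C4a–C5 and C8–C8a; if the addition is stepwise, a vinylogous Mukaiyama–Michael attack at C8a is followed by 6-exo-trig closure of the sulfinyl-stabilised enolate onto the ester carbon, with the same outcome. No stereocentre is created in the product, because the four sp3 centres of 18 are erased on aromatisation and C2 and C3 are spectators under neutral thermal conditions. The step needs regioselectivity, which the matched polarisation of the diene (C4 nucleophilic) and the sulfinyl enone (C6 electrophilic) should secure, and it needs cycloaddition to outrun β-elimination of O1, which the absence of base and the extra activation by sulfur are meant to ensure.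

Step 11
Reactants: 20 (2R,3R)-2-Ar-3-(tert-butyldimethylsilyloxy)-5-hydroxy-7-methoxy-8-(3-methylbut-2-enyl)chroman-4-one
Product: 21 (2R,3R)-3,5-dihydroxy-2-(4-hydroxy-3-methoxyphenyl)-7-methoxy-8-(3-methylbut-2-enyl)chroman-4-one
Conditions: HF·pyridine, pyridine/THF, 0 °C→rt
Reagents that add atoms: none
Why: Fluoride-mediated silyl ether cleavage under pyridine-buffered, non-basic conditions should remove both TBS groups without ring opening, epimerisation or oxidation of the base-sensitive trans-dihydroflavonol and without touching the prenyl alkene.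

Compound list
1 | vanillin (4-hydroxy-3-methoxybenzaldehyde) | COc1cc(C=O)ccc1O | starting material
2 | 4-(tert-butyldimethylsilyloxy)-3-methoxybenzaldehyde | COc1cc(C=O)ccc1O[Si](C)(C)C(C)(C)C | intermediate
3 | Danishefsky's diene, (E)-1-methoxy-3-(trimethylsilyloxy)buta-1,3-diene | CO/C=C/C(=C)O[Si](C)(C)C | starting material
4 | Mukaiyama aldol adduct, (S,E)-5-Ar-1-methoxy-5-(trimethylsilyloxy)pent-1-en-3-one | COc1cc([C@H](CC(=O)/C=C/OC)O[Si](C)(C)C)ccc1O[Si](C)(C)C(C)(C)C | intermediate
5 | (S)-2-[4-(tert-butyldimethylsilyloxy)-3-methoxyphenyl]-2,3-dihydro-4H-pyran-4-one | COc1cc([C@H]2OC=CC(=O)C2)ccc1O[Si](C)(C)C(C)(C)C | intermediate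
6 | (S)-2-Ar-4-(trimethylsilyloxy)-2H-pyran (silyl dienol ether) | COc1cc([C@H]2OC=CC(O[Si](C)(C)C)=C2)ccc1O[Si](C)(C)C(C)(C)C | intermediate
7 | (2R,3R)-2-Ar-3-(trimethylsilyloxy)-2,3-dihydro-4H-pyran-4-one | COc1cc([C@H]2OC=CC(=O)[C@@H]2O[Si](C)(C)C)ccc1O[Si](C)(C)C(C)(C)C | intermediate
8 | (2R,3R)-2-Ar-3-hydroxy-2,3-dihydro-4H-pyran-4-one (2,3-trans) | COc1cc([C@H]2OC=CC(=O)[C@@H]2O)ccc1O[Si](C)(C)C(C)(C)C | intermediate
9 | (2R,3R)-2-Ar-3-(tert-butyldimethylsilyloxy)-2,3-dihydro-4H-pyran-4-one | COc1cc([C@H]2OC=CC(=O)[C@@H]2O[Si](C)(C)C(C)(C)C)ccc1O[Si](C)(C)C(C)(C)C | intermediate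
10 | (2R,3R)-2-Ar-3-(tert-butyldimethylsilyloxy)-6-chloro-5-(p-tolylthio)tetrahydropyran-4-one (C5 and C6 undefined) | COc1cc([C@H]2OC(Cl)C(Sc3ccc(C)cc3)C(=O)[C@@H]2O[Si](C)(C)C(C)(C)C)ccc1O[Si](C)(C)C(C)(C)C | intermediate
11 | (2R,3R)-2-Ar-3-(tert-butyldimethylsilyloxy)-5-(p-tolylthio)-2,3-dihydro-4H-pyran-4-one | COc1cc([C@H]2OC=C(Sc3ccc(C)cc3)C(=O)[C@@H]2O[Si](C)(C)C(C)(C)C)ccc1O[Si](C)(C)C(C)(C)C | intermediate
12 | (2R,3R)-2-Ar-3-(tert-butyldimethylsilyloxy)-5-(p-tolylsulfinyl)-2,3-dihydro-4H-pyran-4-one (sulfur epimers) | COc1cc([C@H]2OC=C(S(=O)c3ccc(C)cc3)C(=O)[C@@H]2O[Si](C)(C)C(C)(C)C)ccc1O[Si](C)(C)C(C)(C)C | intermediate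
13 | methyl acetoacetate | COC(=O)CC(C)=O | starting material
14 | prenyl bromide (1-bromo-3-methylbut-2-ene) | CC(C)=CCBr | starting material
15 | methyl 7-methyl-3-oxooct-6-enoate | COC(=O)CC(=O)CCC=C(C)C | intermediate
16 | methyl (E)-3-methoxy-7-methylocta-2,6-dienoate | CO/C(CCC=C(C)C)=C/C(=O)OC | intermediate
17 | 1,3-dimethoxy-7-methyl-1-(trimethylsilyloxy)octa-1,3,6-triene (geometric mixture) | COC(O[Si](C)(C)C)=CC(OC)=CCC=C(C)C | intermediate
18 | cycloadduct, (2R,3R)-2-Ar-3-(tert-butyldimethylsilyloxy)-5,7-dimethoxy-8-(3-methylbut-2-enyl)-4a-(p-tolylsulfinyl)-5-(trimethylsilyloxy)-2,3,4a,5,8,8a-hexahydrochromen-4-one (new centres undefined) | COc1cc([C@H]2OC3C(CC=C(C)C)C(OC)=CC(OC)(O[Si](C)(C)C)C3(S(=O)c3ccc(C)cc3)C(=O)[C@@H]2O[Si](C)(C)C(C)(C)C)ccc1O[Si](C)(C)C(C)(C)C | intermediate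
19 | (2R,3R)-2-Ar-3-(tert-butyldimethylsilyloxy)-7-methoxy-8-(3-methylbut-2-enyl)-5-(trimethylsilyloxy)chroman-4-one | COc1cc([C@H]2Oc3c(CC=C(C)C)c(OC)cc(O[Si](C)(C)C)c3C(=O)[C@@H]2O[Si](C)(C)C(C)(C)C)ccc1O[Si](C)(C)C(C)(C)C | intermediate
20 | (2R,3R)-2-Ar-3-(tert-butyldimethylsilyloxy)-5-hydroxy-7-methoxy-8-(3-methylbut-2-enyl)chroman-4-one | COc1cc([C@H]2Oc3c(CC=C(C)C)c(OC)cc(O)c3C(=O)[C@@H]2O[Si](C)(C)C(C)(C)C)ccc1O[Si](C)(C)C(C)(C)C | intermediate
21 | (2R,3R)-3,5-dihydroxy-2-(4-hydroxy-3-methoxyphenyl)-7-methoxy-8-(3-methylbut-2-enyl)chroman-4-one (2,3-trans) | COc1cc([C@H]2Oc3c(CC=C(C)C)c(OC)cc(O)c3C(=O)[C@@H]2O)ccc1O | target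

Total step count: 11. Longest linear sequence: 8 steps (steps 1–6, 10, 11); the diene branch (steps 7–9) joins at step 10.

Steps most likely to fail

1. Step 10 (proposed new method). The vinylogous ester may be too weak a 2π partner, so the diene could hydrolyse or merely add in conjugate fashion before ring closure. The pyranone could also open by β-elimination of O1, and aromatisation could stall after the sulfenic acid is lost. Fallback with known chemistry, setting out from 1 and returning at 20: the A ring is taken from a ready-made phloroglucinol and the prenyl group is moved to C8 by sigmatropic rearrangement.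
   - Vanillin 1 would be converted into 3-methoxy-4-(methoxymethoxy)benzaldehyde F1 (MOMCl, iPr2NEt).
   - Commercial 2′,6′-dihydroxy-4′-methoxyacetophenone would be converted into 4′-methoxy-2′,6′-bis(methoxymethoxy)acetophenone F2 (MOMCl, NaH, DMF).
   - Claisen–Schmidt condensation (KOH, EtOH) would give the (E)-chalcone F3.
   - Julia–Colonna epoxidation (poly-L-leucine, urea–H2O2, DBU, THF) should give the (2R,3S)-epoxy ketone F4.
   - HCl in MeOH would remove the three MOM groups and let a phenol open the epoxide at the benzylic carbon, giving (2R,3R)-3,5-dihydroxy-2-(4-hydroxy-3-methoxyphenyl)-7-methoxychroman-4-one F5. C3 keeps the configuration of the epoxide carbon next to the ketone, and trans is the stable arrangement at C2.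
   - Silylation of the 3- and 4′-hydroxyls (TBSOTf, 2,6-lutidine; the chelated 5-OH reacts last) would give the bis-TBS ether F6.
   - Mitsunobu etherification with 3-methylbut-2-en-1-ol (PPh3, DIAD) would give the 5-O-prenyl ether F7.
   - Eu(fod)3-catalysed para-Claisen–Cope rearrangement (CHCl3, 60 °C) would move the prenyl group from O5 to C8 and arrive at 20.

2. Step 3. The lithium enolate may open the ring by β-elimination of O1 before it is silylated, or oxygen may be delivered with poor facial or site selectivity to the dienol ether. Fallback setting out from 5 and returning at 8: oxidative α′-acetoxylation with Mn(OAc)3 (benzene, reflux), which needs neither a free enolate nor a silyl enol ether, should place the acetate trans to the aryl group and give (2R,3R)-2-Ar-3-acetoxy-2,3-dihydro-4H-pyran-4-one F8. Lipase-catalysed hydrolysis at pH 7 would then free the alcohol 8 without touching the aryl silyl ether.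

3. Step 5. The sulfenyl chloride may react sluggishly with the deactivated enol ether bond, or sulfenylate the electron-rich aryl ring or C3 instead. Fallback setting out from 9 and returning at 11: the polarity of the C–S bond formation is reversed. α-Iodination of the enone (I2, pyridine, CH2Cl2) would give (2R,3R)-2-Ar-3-(tert-butyldimethylsilyloxy)-5-iodo-2,3-dihydro-4H-pyran-4-one F9, and palladium-catalysed C–S coupling with 4-methylbenzenethiol (Pd2(dba)3, Xantphos, iPr2NEt, dioxane) would give sulfide 11.

Further compounds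
F1 | step 10 | 3-methoxy-4-(methoxymethoxy)benzaldehyde | COCOc1ccc(C=O)cc1OC
F2 | step 10 | 1-[4-methoxy-2,6-bis(methoxymethoxy)phenyl]ethan-1-one | COCOc1cc(OC)cc(OCOC)c1C(C)=O
F3 | step 10 | (E)-1-[4-methoxy-2,6-bis(methoxymethoxy)phenyl]-3-[3-methoxy-4-(methoxymethoxy)phenyl]prop-2-en-1-one | COCOc1ccc(/C=C/C(=O)c2c(OCOC)cc(OC)cc2OCOC)cc1OC
F4 | step 10 | [(2R,3S)-3-[3-methoxy-4-(methoxymethoxy)phenyl]oxiran-2-yl][4-methoxy-2,6-bis(methoxymethoxy)phenyl]methanone (trans epoxide) | COCOc1cc(OC)cc(OCOC)c1C(=O)[C@@H]1O[C@H]1c1ccc(OCOC)c(OC)c1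
F5 | step 10 | (2R,3R)-3,5-dihydroxy-2-(4-hydroxy-3-methoxyphenyl)-7-methoxychroman-4-one | COc1cc([C@H]2Oc3cc(OC)cc(O)c3C(=O)[C@@H]2O)ccc1O
F6 | step 10 | (2R,3R)-2-Ar-3-(tert-butyldimethylsilyloxy)-5-hydroxy-7-methoxychroman-4-one | COc1cc([C@H]2Oc3cc(OC)cc(O)c3C(=O)[C@@H]2O[Si](C)(C)C(C)(C)C)ccc1O[Si](C)(C)C(C)(C)C
F7 | step 10 | (2R,3R)-2-Ar-3-(tert-butyldimethylsilyloxy)-7-methoxy-5-(3-methylbut-2-enyloxy)chroman-4-one | COc1cc([C@H]2Oc3cc(OC)cc(OCC=C(C)C)c3C(=O)[C@@H]2O[Si](C)(C)C(C)(C)C)ccc1O[Si](C)(C)C(C)(C)C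
F8 | step 3 | (2R,3R)-2-Ar-3-acetoxy-2,3-dihydro-4H-pyran-4-one | COc1cc([C@H]2OC=CC(=O)[C@@H]2OC(C)=O)ccc1O[Si](C)(C)C(C)(C)C
F9 | step 5 | (2R,3R)-2-Ar-3-(tert-butyldimethylsilyloxy)-5-iodo-2,3-dihydro-4H-pyran-4-one | COc1cc([C@H]2OC=C(I)C(=O)[C@@H]2O[Si](C)(C)C(C)(C)C)ccc1O[Si](C)(C)C(C)(C)C
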